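## The problem

3,5,6-Tribromo-1H-indole 13 is a flat pyrrole–benzene bicycle without a stereocentre, so the task is purely regiochemical: three bromines must end up at C3, C5 and C6 and nowhere else. The bromine at C3 is the easy one, because C3 is the most nucleophilic carbon of an indole. The vicinal pair at C5 and C6 is not, since electrophilic bromination of an indole does not separate C5 and C6 cleanly from C2, C4 and C7 and is accompanied by oxidation. This pattern must therefore be bought in a benzenoid starting material or written into the benzene ring when that ring is made. The free N–H 3-bromoindole is sensitive to acid, light and oxidants, which calls for an electron-withdrawing group on nitrogen until the last step and a basic, non-reductive unmasking; once carbon–bromine bonds are present, low-valent metals, organolithium reagents and dissolving-metal conditions are best avoided. The feature that opens a ring-forming answer is that C5 and C6 are neighbours with identical substituents, flanked by unsubstituted C4–H and C7–H, while the C3a–C7a bond is shared with the pyrrole ring. C4, C3a, C7a and C7 can therefore be the diene of a pyrrole-fused 2-pyranone, and C5 and C6 the two carbons of a symmetric alkyne whose silicon substituents are placeholders for bromine. The only stereocentres that ever appear are the two bridgeheads of a transient cycloadduct, and they vanish when carbon dioxide is lost.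

## Retrosynthesis

**13 from 12.** The N–S bond is cut first, which traces the target to its N-phenylsulfonyl derivative 12. Keeping the sulfonyl group to the end protects the 3-bromoindole from acid and oxidants and damps C2 during bromination. The forward step only has to cleave a sulfonamide with hydroxide without touching three aryl bromides.

**12 from 11.** All three C–Br bonds are cut together. C5–Br and C6–Br go back to C–Si bonds and C3–Br to C–H, which gives the halogen-free indole 11, 1-(phenylsulfonyl)-5,6-bis(trimethylsilyl)-1H-indole. Against a stepwise introduction this saves operations, and the positions of the ring bromines are dictated by where silicon sits, not by the directing effects of the indole. The forward reaction must be ipso-selective at the silicon-bearing carbons, faster than protodesilylation, and silent at C2, C4 and C7.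

**11 from 8 and 9.** The bonds C4–C5 and C6–C7 are cut. This is preferred over cuts in the pyrrole ring because it builds the benzene ring, where the difficult substitution pattern lies. The two-carbon partner, bis(trimethylsilyl)acetylene 9, is symmetric, so no regiochemical question exists. The four-carbon partner is the quinoid 2-pyranone 8, 1-(phenylsulfonyl)pyrano[3,4-b]pyrrol-5(1H)-one, whose diene termini are the future C4 and C7. The forward reaction is a thermal [4+2] addition to bridged lactone 10 followed by extrusion of carbon dioxide, and with a hindered alkyne it must outrun self-reaction of the diene.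

**8 from 6.** The lactone C–O bond is cut, which leads to the ortho-formyl heteroarylacetic acid 6. Cyclodehydration by way of mixed anhydride 7 is the established way to such fused pyranones. The precursor is a simple 2,3-disubstituted pyrrole, and the forward step only has to remove one molecule of water.

**6 from 5.** The acid is traced to methyl ester 5 by cutting the ester C–O bond. The ester is the form in which the side chain is made and carried through the formylation, and the forward hydrolysis must leave the N–S bond and the aldehyde alone.

**5 from 4.** The C2–CHO bond is cut to give methyl 2-[1-(phenylsulfonyl)-1H-pyrrol-3-yl]acetate 4. The reverse order (formyl first, side chain second) is rejected because a 2-acylpyrrole sends electrophiles to C4, not C3. The forward formylation must choose C2 over C5.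

**4 from 3.** The acetic ester chain is traced to the acetyl group of ketone 3 through an oxidative 1,2-aryl shift, so the ring–carbon bond moves from the carbonyl carbon to the former methyl carbon. This makes the two-carbon chain from the one carbon substituent that can be put on C3 directly. The forward reaction has to oxidise the ketone without oxidising the pyrrole ring.

**3 from 1 and 2.** The C3–acyl bond is cut, which leads to 1-(phenylsulfonyl)-1H-pyrrole 1 and acetyl chloride 2. Friedel–Crafts acylation of the N-sulfonylpyrrole is the one direct and reliable way to put carbon on the β-position of a pyrrole. The sulfonyl group bought with 1 thus directs the acylation, survives the oxidation, stabilises the diene, tames the bromination and is removed only at the end.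

## Roads not taken

Alternative 1: The cut is C3–C3a, made on the enamino ester methyl (Z)-3-[(4,5-dibromo-2-iodophenyl)amino]prop-2-enoate A2, which would come from 4,5-dibromo-2-iodoaniline A3 and methyl prop-2-ynoate A4 by conjugate addition.
- Forward key step: zerovalent palladium inserts into the carbon–iodine bond of A2, the aryl group adds to the ester-bearing enamine carbon, and β-hydride elimination gives methyl 5,6-dibromo-1H-indole-3-carboxylate A1. Saponification of A1 and ipso-bromodecarboxylation at C3 would then lead to 13.
- Merits: both ring bromines are fixed by A3, the ester blocks and later marks C3, every reaction type is familiar, and the count is about five steps from A3.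
- Weak points: the catalyst must choose one carbon–iodine bond over two carbon–bromine bonds on the same ring, A3 itself needs a regioselective iodination, and the acid derived from A1 must exchange its carboxyl group for bromine without attack at C2.
- Comparison: this road is shorter than the eight steps chosen here and avoids a high-temperature cycloaddition, so on step economy it is the better plan. The chosen plan sets against it that no low-valent metal ever meets a carbon–halogen bond, that the halogen pattern does not depend on a trihalogenated aniline, and that one halogen-free intermediate, 11, receives all three bromines in a single operation.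

Alternative 2: The benzene ring is cut at C3a–C4 and C7–C7a, which leads back to 3,4-dibromothiophene 1,1-dioxide A6 as an electron-poor diene and tert-butyl 2,3-dihydro-1H-pyrrole-1-carboxylate A7 as an electron-rich dienophile.
- Forward key step: cycloaddition of A6 across the C=C bond of A7 and cheletropic loss of the sulfonyl bridge would give racemic tert-butyl cis-5,6-dibromo-2,3,3a,7a-tetrahydro-1H-indole-1-carboxylate A5.
- Merits: the inverse electron demand is well matched and promises a much lower reaction temperature, both bromines are on the diene from the start, and A6 is symmetric.
- Weak points: A5 lies two oxidation levels below an indole, so four operations follow the key step (dehydrogenation of the carbocycle, oxidation of the pyrroline ring, removal of the carbamate, bromination at C3). The cyclohexadiene of A5 can also aromatise by cleavage of the allylic C7a–N bond instead of by loss of hydrogen, and A6 dimerises readily.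
- Comparison: the key step is probably easier than the one chosen here, which is a real advantage. The chosen plan answers with an adduct that aromatises by itself through loss of carbon dioxide, so no oxidation-state adjustment and no stereocentre has to be handled afterwards.

Alternative 3: The cut is N1–C2 together with C3–Br, made on N-[4,5-dibromo-2-[(trimethylsilyl)ethynyl]phenyl]-4-methylbenzenesulfonamide A9, which would be assembled from A3 by Sonogashira coupling at the iodide and N-tosylation.
- Forward key step: copper dibromide CuBr2 A10 activates the alkyne of A9, nitrogen closes in a 5-endo-dig mode, and the C3–copper bond is converted to C3–Br to give 3,5,6-tribromo-1-tosyl-2-(trimethylsilyl)-1H-indole A8. Fluoride or base would then remove the C2 silyl group and the tosyl group of A8.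
- Merits: ring closure and C3 bromination are one step, the bromine pattern is fixed by A3, the conditions are mild, and the sequence is about five steps.
- Weak points: a zerovalent palladium step must again discriminate iodide from bromide on a trihaloarene, and two auxiliary groups (C2–Si and N–Ts) must be taken off the sensitive 3-bromoindole A8.
- Comparison: judged by length and by the reliability of each step this road is at least as good as the chosen plan and probably the more practical one. The chosen plan sets against it the construction of the benzene ring from cheap, halogen-free building blocks, the absence of metal-catalysed couplings next to carbon–bromine bonds, and one late operation that installs all three bromines. Its price is a demanding cycloaddition.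

Key step: step 6

## Route

Remarks on the chemistry:
- Acid 6 may equilibrate with its cyclic hydroxylactone form; it is written and counted in the open form.
- Cycloadduct 10 is racemic and is drawn as one enantiomer.
- The aldehyde oxygen of 5 is taken to come from water in the hydrolytic work-up.

Step 1
Reactants: 1 1-(phenylsulfonyl)-1H-pyrrole; 2 acetyl chloride
Product: 3 1-[1-(phenylsulfonyl)-1H-pyrrol-3-yl]ethan-1-one
Conditions: AlCl3, CH2Cl2, 0 °C → rt; ice/aq. HCl work-up
Reagents that add atoms: none
Why: Friedel–Crafts acylation; with AlCl3 and an acyl chloride, 1-(arylsulfonyl)pyrroles are acylated at the β-carbon C3 and not at C2, and the deactivated ketone does not react a second time.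

Step 2
Reactants: 3 1-[1-(phenylsulfonyl)-1H-pyrrol-3-yl]ethan-1-one
Product: 4 methyl 2-[1-(phenylsulfonyl)-1H-pyrrol-3-yl]acetate
Conditions: Tl(NO3)3·3H2O, MeOH, HClO4 (cat.), rt
Reagents that add atoms: methanol, CO
Why: Oxidative rearrangement of an aryl methyl ketone with trivalent thallium: oxythallation of the enol, 1,2-shift of the pyrrol-3-yl group to the former methyl carbon with departure of monovalent thallium, and capture by methanol should give the arylacetic ester; the sulfonyl group keeps the ring itself from being oxidised.

Step 3
Reactants: 4 methyl 2-[1-(phenylsulfonyl)-1H-pyrrol-3-yl]acetate
Product: 5 methyl 2-[2-formyl-1-(phenylsulfonyl)-1H-pyrrol-3-yl]acetate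
Conditions: Cl2CHOMe, AlCl3, CH2Cl2, −20 → 0 °C; then H2O
Reagents that add atoms: dichloromethyl methyl ether, COC(Cl)Cl; water, O
Why: Rieche formylation; unlike acylation with acyl chlorides, formylation of N-sulfonylpyrroles with this small electrophile goes to an α-carbon, and of the two α-carbons C2 is the one activated by the adjacent alkyl substituent; the α-chloro ether adduct is hydrolysed to the aldehyde on work-up.

Step 4
Reactants: 5 methyl 2-[2-formyl-1-(phenylsulfonyl)-1H-pyrrol-3-yl]acetate
Product: 6 2-[2-formyl-1-(phenylsulfonyl)-1H-pyrrol-3-yl]acetic acid
Conditions: 2 M HCl (aq), 1,4-dioxane, 70 °C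
Reagents that add atoms: water, O
Why: Acid-catalysed ester hydrolysis; acid is chosen because hydroxide would cleave the N–S bond of a 2-acylated N-sulfonylpyrrole, whereas the sulfonamide and the aldehyde are stable to aqueous acid.

Step 5
Reactants: 6 2-[2-formyl-1-(phenylsulfonyl)-1H-pyrrol-3-yl]acetic acid
Product: 8 1-(phenylsulfonyl)pyrano[3,4-b]pyrrol-5(1H)-one, via mixed acetic anhydride 7 (not isolated)
Conditions: Ac2O, toluene, 90 °C; evaporation, crystallisation
Reagents that add atoms: none
Why: Cyclodehydration of an ortho-formyl arylacetic acid, the standard entry to 2-benzopyran-3-ones and their indole, pyrrole and thiophene analogues: the acid is activated as mixed anhydride 7, the formyl oxygen closes the six-membered lactone, and loss of acetic acid with the C4 proton gives the quinoid 2-pyranone, which in the hetero-fused series should be isolable.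

Step 6
Reactants: 8 1-(phenylsulfonyl)pyrano[3,4-b]pyrrol-5(1H)-one; 9 bis(trimethylsilyl)acetylene
Product: 11 1-(phenylsulfonyl)-5,6-bis(trimethylsilyl)-1H-indole, via bridged lactone cycloadduct 10 (not isolated)
Conditions: 9 (15 equiv), 1,2-dichlorobenzene, sealed tube, 180 °C, Ar
Reagents that add atoms: none
Why: Diels–Alder reaction followed by retro-Diels–Alder loss of CO2: the quinoid diene C4=C3a–C7a=C7 of 8 adds suprafacially across the triple bond of 9, forming the C4–C5 and C6–C7 bonds and regenerating the aromatic pyrrole in bridged lactone 10. At the reaction temperature 10 ejects CO2 in a second pericyclic step, and the new six-membered ring becomes the benzene ring of 11. The closest known reaction types are the alkyne cycloaddition–decarboxylation of pyrano[3,4-b]pyrrol-5(1H)-ones and pyrano[3,4-b]indol-3-ones to indoles and carbazoles, and the same sequence between monocyclic 2-pyranones and bis(silyl)alkynes. The one ring that is closed, the carbocycle, is closed by intermolecular [4+2] annulation (four diene carbons plus two alkyne carbons, two σ bonds in one step) and not by cyclisation of a chain. No stereocentre survives: the two bridgeheads of 10 are tied cis by the bicycle, 10 is racemic, and both centres become sp2 when CO2 leaves. No regioselectivity is needed because 9 is symmetric. The selectivity that is needed is for cycloaddition over self-reaction of the diene, and it is secured by the gain of pyrrole aromaticity in the first step, by a large excess of the alkyne, and by the sulfonyl group, which removes the N–H and damps the nucleophilicity of the pyrrole.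

Step 7
Reactants: 11 1-(phenylsulfonyl)-5,6-bis(trimethylsilyl)-1H-indole
Product: 12 3,5,6-tribromo-1-(phenylsulfonyl)-1H-indole
Conditions: Br2 (3.5 equiv), pyridine, CH2Cl2, 0 °C → rt
Reagents that add atoms: bromine, BrBr
Why: Electrophilic ipso-bromodesilylation of the two aryl–silicon bonds (β-silyl-stabilised arenium ions, relief of the ortho-disilyl strain) and electrophilic substitution at C3 of the N-sulfonylindole, all by the same reagent; pyridine traps the hydrogen bromide from the C3 substitution so that protodesilylation should not compete, and the sulfonyl group keeps C2 unreactive.

Step 8
Reactants: 12 3,5,6-tribromo-1-(phenylsulfonyl)-1H-indole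
Product: 13 3,5,6-tribromo-1H-indole
Conditions: NaOH (aq), 1,4-dioxane, 60 °C; aq. NH4Cl work-up, exclusion of light
Reagents that add atoms: none
Why: Nucleophilic cleavage of the sulfonamide N–S bond by hydroxide; the tribromoindolide is a good leaving group, aryl bromides are inert to aqueous base, and the N–H 3-bromoindole is released under the basic, non-oxidising conditions it tolerates.

## Compound list

1 | 1-(phenylsulfonyl)-1H-pyrrole | O=S(=O)(c1ccccc1)n1cccc1 | starting material
2 | acetyl chloride | CC(Cl)=O | starting material
3 | 1-[1-(phenylsulfonyl)-1H-pyrrol-3-yl]ethan-1-one (3-acetyl-1-(phenylsulfonyl)pyrrole) | CC(=O)c1ccn(S(=O)(=O)c2ccccc2)c1 | intermediate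
4 | methyl 2-[1-(phenylsulfonyl)-1H-pyrrol-3-yl]acetate | COC(=O)Cc1ccn(S(=O)(=O)c2ccccc2)c1 | intermediate
5 | methyl 2-[2-formyl-1-(phenylsulfonyl)-1H-pyrrol-3-yl]acetate | COC(=O)Cc1ccn(S(=O)(=O)c2ccccc2)c1C=O | intermediate
6 | 2-[2-formyl-1-(phenylsulfonyl)-1H-pyrrol-3-yl]acetic acid | OC(=O)Cc1ccn(S(=O)(=O)c2ccccc2)c1C=O | intermediate
7 | acetic 2-[2-formyl-1-(phenylsulfonyl)-1H-pyrrol-3-yl]acetic anhydride (mixed anhydride, not isolated) | CC(=O)OC(=O)Cc1ccn(S(=O)(=O)c2ccccc2)c1C=O | intermediate
8 | 1-(phenylsulfonyl)pyrano[3,4-b]pyrrol-5(1H)-one | O=C1C=C2C=CN(S(=O)(=O)c3ccccc3)C2=CO1 | intermediate
9 | bis(trimethylsilyl)acetylene | C[Si](C)(C)C#C[Si](C)(C)C | starting material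
10 | bridged lactone cycloadduct: bicyclo[2.2.2]octadiene in which the future indole carbons C4 and C7 are joined by a –C(=O)–O– bridge (carbonyl carbon on C4, oxygen on C7), by the pyrrole C3a=C7a bond and by the bis(trimethylsilyl)-substituted C5=C6 bond; N-phenylsulfonyl; racemic, not isolated | O=C1O[C@@H]2C([Si](C)(C)C)=C([Si](C)(C)C)[C@H]1c4ccn(S(=O)(=O)c3ccccc3)c24 | intermediate
11 | 1-(phenylsulfonyl)-5,6-bis(trimethylsilyl)-1H-indole | C[Si](C)(C)c1cc2ccn(S(=O)(=O)c3ccccc3)c2cc1[Si](C)(C)C | intermediate
12 | 3,5,6-tribromo-1-(phenylsulfonyl)-1H-indole | O=S(=O)(c1ccccc1)n1cc(Br)c2cc(Br)c(Br)cc21 | intermediate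
13 | 3,5,6-tribromo-1H-indole | Brc1cc2[nH]cc(Br)c2cc1Br | target

## Step count and risk

Total step count: 8. Longest linear sequence: 8 steps, from 1 to 13.

**Risk at step 6, the key step.** The cycloaddition of the hindered, unactivated alkyne may be slower than thermal self-reaction of the quinoid diene (dimerisation, polymerisation), so that 8 is consumed before the carbocycle forms. The fallback keeps the same two bonds and the same ring closure but replaces the silyl placeholders by boron ones on a more electron-poor alkyne. It sets out from 8, which is heated in 1,2-dichlorobenzene with 2,2'-(ethyne-1,2-diyl)bis(4,4,5,5-tetramethyl-1,3,2-dioxaborolane), an alkynylboronate of the kind that adds to 2-pyranones with loss of CO2. This should give 1-(phenylsulfonyl)-5,6-bis(4,4,5,5-tetramethyl-1,3,2-dioxaborolan-2-yl)-1H-indole F1. Bromodeboronation of F1 with CuBr2 in aqueous methanol at 80 °C should then give 5,6-dibromo-1-(phenylsulfonyl)-1H-indole F2. Br2 in CH2Cl2 would brominate C3 of F2 and bring the route back at 12.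

**Risk at step 7.** Protodesilylation by the hydrogen bromide released in the C3 substitution may outrun ipso-bromination, above all at the second silicon-bearing carbon, which then sits next to a bromine on a deactivated ring. The fallback separates the two kinds of C–Br bond formation. It sets out from 11, whose two C–Si bonds are exchanged first with N-bromosuccinimide in acetonitrile, a reagent that releases no acid and does not readily attack C3 of an N-sulfonylindole. This should give 5,6-dibromo-1-(phenylsulfonyl)-1H-indole F2, the compound also met in the fallback for step 6. Bromination of C3 of F2 with Br2 in CH2Cl2, when no silicon is left to be lost, returns the route at 12.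

**Risk at step 3.** Site selectivity may be poor: attack at C5, the unhindered α-carbon, or at C4 may compete with attack at C2, which lies between the sulfonyl group and the side chain. The fallback moves the formylation to the N–H pyrrole, where a 3-alkyl group directs to the adjacent α-carbon and no bulky N-substituent is in the way. It sets out from 4: NaOMe in MeOH at reflux should remove the sulfonyl group and give methyl 2-(1H-pyrrol-3-yl)acetate F3. Vilsmeier–Haack formylation of F3 (POCl3, DMF, then aqueous NaOAc) should give methyl 2-(2-formyl-1H-pyrrol-3-yl)acetate F4. NaH and benzenesulfonyl chloride in THF at 0 °C put the sulfonyl group back on F4, and the route is rejoined at 5.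

**Risk at step 5.** The quinoid lactone may self-condense or be ring-opened by moisture during concentration and isolation. The fallback no longer isolates the diene. It sets out from 6, which is heated with Ac2O and a large excess of 9 in a sealed vessel at 160–180 °C, so that 8 is trapped by the alkyne as it forms, as is usual for the non-isolable 2-benzopyran-3-ones. The route is rejoined at 11, and no new compound is made.

## Further compounds

F1 | step 6 | 1-(phenylsulfonyl)-5,6-bis(4,4,5,5-tetramethyl-1,3,2-dioxaborolan-2-yl)-1H-indole | CC1(C)OB(OC1(C)C)c1cc2ccn(S(=O)(=O)c3ccccc3)c2cc1B1OC(C)(C)C(C)(C)O1
F2 | step 6 | 5,6-dibromo-1-(phenylsulfonyl)-1H-indole | O=S(=O)(c1ccccc1)n1ccc2cc(Br)c(Br)cc21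
F3 | step 3 | methyl 2-(1H-pyrrol-3-yl)acetate | COC(=O)Cc1cc[nH]c1
F4 | step 3 | methyl 2-(2-formyl-1H-pyrrol-3-yl)acetate | COC(=O)Cc1cc[nH]c1C=O
F0 | step 5 | none | none
A1 | alternative 1 | methyl 5,6-dibromo-1H-indole-3-carboxylate | COC(=O)c1c[nH]c2cc(Br)c(Br)cc12
A2 | alternative 1 | methyl (Z)-3-[(4,5-dibromo-2-iodophenyl)amino]prop-2-enoate | COC(=O)/C=C\Nc1cc(Br)c(Br)cc1I
A3 | alternative 1 | 4,5-dibromo-2-iodoaniline | Nc1cc(Br)c(Br)cc1I
A4 | alternative 1 | methyl prop-2-ynoate | COC(=O)C#C
A5 | alternative 2 | tert-butyl cis-5,6-dibromo-2,3,3a,7a-tetrahydro-1H-indole-1-carboxylate (racemic, one enantiomer drawn) | CC(C)(C)OC(=O)N1CC[C@@H]2C=C(Br)C(Br)=C[C@H]12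
A6 | alternative 2 | 3,4-dibromothiophene 1,1-dioxide | O=S1(=O)C=C(Br)C(Br)=C1
A7 | alternative 2 | tert-butyl 2,3-dihydro-1H-pyrrole-1-carboxylate | CC(C)(C)OC(=O)N1CCC=C1
A8 | alternative 3 | 3,5,6-tribromo-1-tosyl-2-(trimethylsilyl)-1H-indole | Cc1ccc(cc1)S(=O)(=O)n1c([Si](C)(C)C)c(Br)c2cc(Br)c(Br)cc21
A9 | alternative 3 | N-[4,5-dibromo-2-[(trimethylsilyl)ethynyl]phenyl]-4-methylbenzenesulfonamide | Cc1ccc(cc1)S(=O)(=O)Nc1cc(Br)c(Br)cc1C#C[Si](C)(C)C
A10 | alternative 3 | copper dibromide, CuBr2 | [Cu+2].[Br-].[Br-]
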